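**Retrosynthetic overview**

1. Target: (3'S,6E,6'E)-3'-hydroxy-4',5'-didehydro-4,5'-retro-β,β-caroten-3-one (eschscholtzxanthone). Carotenoid numbering: ring A (cyclohexenone) C1–C6, chain C7–C15 then C15'–C7', ring B (hydroxycyclohexene) C1'–C6'.
2. Enabling feature: one unbroken conjugated path of thirteen π bonds, C3=O, C4=C5 (ring A), exocyclic C6=C7, the chain, exocyclic C7'=C6', C5'=C4' (ring B). This is the formal 1,22-dehydration product (C6–OH, C4'–H) of an ordinary carotenoid polyene, in which every chain double bond, C11'=C12' included, ends as a single bond.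
3. Key disconnection: C11'–C12', made by Wittig union of C25 aldehyde 9 (ring A, masked ketone, tertiary C6–OH) with C15 phosphonium salt 16 (ring B, C3' stereocentre). The same flask is then acidified to trigger the biomimetic retro-shift and unmask the ketone; only O-desilylation follows.
4. Fragments: 9 from 4-oxoisophorone plus enynol 3 (acetylide addition, trans-reduction) and Wittig with C10 dialdehyde 8; 16 from (4R,6R)-actinol by enol triflate/Stille coupling with the stannane of the same enynol.
5. Ring order: both carbocycles are bought and none is formed; the only ring made is the temporary dioxolane (step 1), opened again in step 11.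

Key step: step 11

Remark: intermediates 4–9 and 17 are racemic at the ring A carbinol carbon (C6), and 9 and 17 may contain Z isomers at the Wittig-made bonds; both elements vanish in step 11, so the SMILES show the C6-unspecified, all-E representatives.

**Route**

Step 1
Reactants: 1 4-oxoisophorone
Product: 2 4-oxoisophorone 4-monoethylene ketal
Conditions: ethylene glycol (1.5 equiv), p-TsOH·H2O (cat.), toluene, reflux, Dean–Stark
Reagents that add atoms: ethylene glycol, OCCO
Why: Acid-catalysed ketalisation with water removal takes the sterically open carbonyl (flanked by CH and CH2) rather than the one flanked by the quaternary carbon and the methyl-bearing alkene carbon, which masks the future C3 ketone and leaves the correct carbonyl for step 2.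

Step 2
Reactants: 2 4-oxoisophorone 4-monoethylene ketal; 3 (2E)-3-methylpent-2-en-4-yn-1-ol
Product: 4 ring A enyne diol
Conditions: 3, n-BuLi (2.05 equiv), THF, −78 → 0 °C; then 2, −78 → 20 °C; H2O
Reagents that add atoms: none
Why: 1,2-Addition of the lithium acetylide (alkoxide–acetylide dianion of 3) to the remaining ketone builds the ring A–chain bond; the new tertiary carbinol centre forms as a racemate, which is harmless because this carbon becomes sp2 in step 11.

Step 3
Reactants: 4 ring A enyne diol
Product: 5 ring A (2E,4E)-diene diol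
Conditions: NaAlH2(OCH2CH2OMe)2 (3 equiv), THF, 0 → 20 °C; aq. NaOH
Reagents that add atoms: none
Why: Alkoxide-directed trans-hydroalumination of the propargylic alcohol (aluminium hydride reduction of propargylic alcohols) should give the (E)-alkene and leave the ketal and the trisubstituted alkene alone.

Step 4
Reactants: 5 ring A (2E,4E)-diene diol
Product: 7 ring A C15 phosphonium bromide, via allylic bromide 6 (not isolated)
Conditions: CBr4 (1.05 equiv), PPh3 (1.05 equiv), 2,6-lutidine (0.2 equiv), CH2Cl2, −20 °C; then PPh3 (1.2 equiv), 20 °C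
Reagents that add atoms: tetrabromomethane, BrC(Br)(Br)Br; triphenylphosphine, c1ccc(cc1)P(c1ccccc1)c1ccccc1
Why: Appel bromination activates only the primary allylic hydroxyl (the tertiary one is too hindered to form the oxyphosphonium ion), and the dienylic bromide is trapped at once by SN2 attack of PPh3 to give the Wittig salt, the lutidine buffer protecting ketal and tertiary carbinol from HBr.

Step 5
Reactants: 7 ring A C15 phosphonium bromide; 8 (2E,4E,6E)-2,7-dimethylocta-2,4,6-trienedial
Product: 9 C25 hydroxy ketal aldehyde
Conditions: 8 (3 equiv), NaOMe (1.05 equiv, added slowly), CH2Cl2/MeOH, 0 → 20 °C, dark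
Reagents that add atoms: none
Why: Wittig olefination of one formyl group of the symmetrical dialdehyde, mono-selectivity resting on the excess of 8 and on the lower electrophilicity of the longer polyenal product; an E/Z mixture at the new C11=C12 bond is acceptable because this bond becomes a single bond in step 11.

Step 6
Reactants: 10 (4R,6R)-actinol
Product: 11 O-triethylsilyl actinol
Conditions: Et3SiCl, imidazole, CH2Cl2, 0 → 20 °C
Reagents that add atoms: chlorotriethylsilane, CC[Si](Cl)(CC)CC
Why: Standard silylation of the secondary alcohol; the triethylsilyl group should survive amide base, cross-coupling, ylide and brief catalytic acid and leave under buffered fluoride at the end.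

Step 7
Reactants: 11 O-triethylsilyl actinol
Product: 12 ring B enol triflate
Conditions: LiN(i-Pr)2, THF, −78 → 0 °C; PhNTf2, −78 → 20 °C
Reagents that add atoms: N-phenylbis(trifluoromethanesulfonimide), FC(F)(F)S(=O)(=O)N(c1ccccc1)S(=O)(=O)C(F)(F)F
Why: Enolisation can only occur towards the methyl-bearing α-carbon because the other α-carbon is quaternary, so the tetrasubstituted lithium enolate forms regiospecifically and is O-sulfonylated (enol triflate formation); the methyl-bearing stereocentre is destroyed on purpose and the silyloxy-bearing one is untouched.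

Step 8
Reactants: 3 (2E)-3-methylpent-2-en-4-yn-1-ol
Product: 13 (2E,4E)-stannyl dienol
Conditions: Bu3SnH (1.1 equiv), PdCl2(PPh3)2 (2 mol%), THF, 0 °C
Reagents that add atoms: tributyltin hydride, CCCC[SnH](CCCC)CCCC
Why: Palladium-catalysed hydrostannation of the terminal alkyne is a syn addition that places tin at the less hindered terminus and so should give the (E)-vinylstannane, a minor internal regioisomer being removed by chromatography.

Step 9
Reactants: 12 ring B enol triflate; 13 (2E,4E)-stannyl dienol
Product: 14 ring B C15 dienol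
Conditions: Pd2(dba)3 (2.5 mol%), AsPh3 (20 mol%), LiCl (3 equiv), N-methylpyrrolidone, 50 °C
Reagents that add atoms: none
Why: Stille cross-coupling: oxidative addition of the enol triflate to zerovalent palladium (chloride from LiCl stabilising the vinylpalladium species), transmetalation from the vinylstannane helped by the weakly bound AsPh3 ligand, and reductive elimination with retention of both alkene geometries, the C–O stereocentre being remote and untouched.

Step 10
Reactants: 14 ring B C15 dienol
Product: 16 ring B C15 phosphonium bromide, via allylic bromide 15 (not isolated)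
Conditions: CBr4 (1.05 equiv), PPh3 (1.05 equiv), 2,6-lutidine (0.2 equiv), CH2Cl2, −20 °C; then PPh3 (1.2 equiv), 20 °C
Reagents that add atoms: tetrabromomethane, BrC(Br)(Br)Br; triphenylphosphine, c1ccc(cc1)P(c1ccccc1)c1ccccc1
Why: Appel bromination of the primary dienylic alcohol followed by SN2 quaternisation of PPh3 at the primary carbon, under buffered acid-free conditions that keep the silyl ether.

Step 11
Reactants: 9 C25 hydroxy ketal aldehyde; 16 ring B C15 phosphonium bromide
Product: 19 3'-O-triethylsilyl eschscholtzxanthone, via C40 Wittig carbinol 17 (not isolated), via retro ketal 18 (not isolated)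
Conditions: 16 (1.15 equiv), KOt-Bu (1.1 equiv), THF, −30 → 0 °C; add 9, 0 → 20 °C, dark; then p-TsOH·H2O (0.3 equiv), 0 °C, 20 min; aq. NaHCO3; crude: I2 (1 mol%), heptane/CH2Cl2, diffuse light, 20 °C
Reagents that add atoms: none
Why: The ylide of 16 attacks the only aldehyde of 9 (Wittig olefination) and joins C11' to C12' as an alkene of irrelevant geometry in the ordinary carotenoid-type polyene 17; catalytic p-TsOH then ionises the tertiary C6 hydroxyl, which is allylic to ring A C4=C5 and to the whole ten-ene chain, to a polyenyl cation delocalised from C6 to C5', loss of the C4' proton moves all ten double bonds by one position (1,22-elimination of water) to give 18, and the water just expelled hydrolyses the now polyene-conjugated dioxolane to the C3 ketone of 19, so the acid stage is a net isomerisation with loss of ethylene glycol. The closest known reactions are the acid-catalysed retro-dehydration of polyenyl carbinols (retinol to anhydroretinol, carotenoid allylic alcohols to retro-didehydro carotenoids) and the Wittig assembly of carotenoids from C15 phosphonium salts; the step also copies the way retro-carotenoids are thought to arise in plants, by hydroxylation of a normal carotenoid and loss of water through the chromophore. No ring is closed and no stereocentre is created: the C6 carbinol centre and the nine chain alkene geometries of 17 are erased, the ten new stereogenic double bonds form under thermodynamic control (chain bonds E from the s-trans polyenyl cation, the exocyclic C6=C7 and C6'=C7' bonds equilibrated by the iodine treatment), and C3' keeps its configuration because its C–O bond is never broken (R in 16 and 17 becomes S in 18 and 19 only because C4' turns sp2 and the CIP priorities change). The selectivity needed is ionisation at C6 rather than C3' and proton loss at C4' rather than from a methyl group: the first is secured by the tertiary, doubly allylic C6–OH against a silyl-protected secondary C3'–O, the second by the reversibility of the cross-conjugated alternatives and by the irreversible unmasking of the C3 carbonyl, which locks the single fully conjugated product.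

Step 12
Reactants: 19 3'-O-triethylsilyl eschscholtzxanthone
Product: 20 (3'S,6E,6'E)-eschscholtzxanthone
Conditions: HF·pyridine, pyridine, THF, 0 °C, dark; crystallisation
Reagents that add atoms: none
Why: Fluoride-driven cleavage of the Si–O bond under buffered conditions leaves the C3'–O bond and hence the stereocentre intact and avoids both strong acid and strong base, to which the allylic carbinol at the end of the polyenone is sensitive; the (6E,6'E) isomer should be collected by crystallisation and the mother liquor re-equilibrated with iodine.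

**Compound list**

1 | 2,6,6-trimethylcyclohex-2-ene-1,4-dione (4-oxoisophorone) | CC1=CC(=O)CC(C)(C)C1=O | starting material
2 | 7,9,9-trimethyl-1,4-dioxaspiro[4.5]dec-6-en-8-one | CC1=CC2(OCCO2)CC(C)(C)C1=O | intermediate
3 | (2E)-3-methylpent-2-en-4-yn-1-ol | C#C/C(C)=C/CO | starting material
4 | (2E)-5-(8-hydroxy-7,9,9-trimethyl-1,4-dioxaspiro[4.5]dec-6-en-8-yl)-3-methylpent-2-en-4-yn-1-ol (racemic) | CC1=CC2(OCCO2)CC(C)(C)C1(O)C#C/C(C)=C/CO | intermediate
5 | (2E,4E)-5-(8-hydroxy-7,9,9-trimethyl-1,4-dioxaspiro[4.5]dec-6-en-8-yl)-3-methylpenta-2,4-dien-1-ol (racemic) | CC1=CC2(OCCO2)CC(C)(C)C1(O)/C=C/C(C)=C/CO | intermediate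
6 | 8-[(1E,3E)-5-bromo-3-methylpenta-1,3-dien-1-yl]-7,9,9-trimethyl-1,4-dioxaspiro[4.5]dec-6-en-8-ol (formed and consumed in step 4) | CC1=CC2(OCCO2)CC(C)(C)C1(O)/C=C/C(C)=C/CBr | intermediate
7 | [(2E,4E)-5-(8-hydroxy-7,9,9-trimethyl-1,4-dioxaspiro[4.5]dec-6-en-8-yl)-3-methylpenta-2,4-dien-1-yl]triphenylphosphonium bromide | CC1=CC2(OCCO2)CC(C)(C)C1(O)/C=C/C(C)=C/C[P+](c1ccccc1)(c1ccccc1)c1ccccc1.[Br-] | intermediate
8 | (2E,4E,6E)-2,7-dimethylocta-2,4,6-trienedial | O=C/C(C)=C/C=C/C=C(C)/C=O | starting material
9 | (2E,4E,6E,8E,10E,12E)-13-(8-hydroxy-7,9,9-trimethyl-1,4-dioxaspiro[4.5]dec-6-en-8-yl)-2,7,11-trimethyltrideca-2,4,6,8,10,12-hexaenal | CC1=CC2(OCCO2)CC(C)(C)C1(O)/C=C/C(C)=C/C=C/C(C)=C/C=C/C=C(C)/C=O | intermediate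
10 | (4R,6R)-4-hydroxy-2,2,6-trimethylcyclohexan-1-one (actinol) | C[C@@H]1C[C@@H](O)CC(C)(C)C1=O | starting material
11 | (4R,6R)-2,2,6-trimethyl-4-[(triethylsilyl)oxy]cyclohexan-1-one | C[C@@H]1C[C@@H](O[Si](CC)(CC)CC)CC(C)(C)C1=O | intermediate
12 | (4R)-2,6,6-trimethyl-4-[(triethylsilyl)oxy]cyclohex-1-en-1-yl trifluoromethanesulfonate | CC1=C(OS(=O)(=O)C(F)(F)F)C(C)(C)C[C@H](O[Si](CC)(CC)CC)C1 | intermediate
13 | (2E,4E)-3-methyl-5-(tributylstannyl)penta-2,4-dien-1-ol | CCCC[Sn](CCCC)(CCCC)/C=C/C(C)=C/CO | intermediate
14 | (2E,4E)-3-methyl-5-[(4R)-2,6,6-trimethyl-4-[(triethylsilyl)oxy]cyclohex-1-en-1-yl]penta-2,4-dien-1-ol | CC1=C(/C=C/C(C)=C/CO)C(C)(C)C[C@H](O[Si](CC)(CC)CC)C1 | intermediate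
15 | {[(1R)-4-[(1E,3E)-5-bromo-3-methylpenta-1,3-dien-1-yl]-3,5,5-trimethylcyclohex-3-en-1-yl]oxy}triethylsilane (formed and consumed in step 10) | CC1=C(/C=C/C(C)=C/CBr)C(C)(C)C[C@H](O[Si](CC)(CC)CC)C1 | intermediate
16 | [(2E,4E)-3-methyl-5-[(4R)-2,6,6-trimethyl-4-[(triethylsilyl)oxy]cyclohex-1-en-1-yl]penta-2,4-dien-1-yl]triphenylphosphonium bromide | CC1=C(/C=C/C(C)=C/C[P+](c2ccccc2)(c2ccccc2)c2ccccc2)C(C)(C)C[C@H](O[Si](CC)(CC)CC)C1.[Br-] | intermediate
17 | C40 carbinol of the normal polyene type: ring A = 8-hydroxy-7,9,9-trimethyl-1,4-dioxaspiro[4.5]dec-6-en-8-yl, all-E 3,7,12,16-tetramethyloctadeca-1,3,5,7,9,11,13,15,17-nonaene-1,18-diyl chain, ring B = (4R)-2,6,6-trimethyl-4-[(triethylsilyl)oxy]cyclohex-1-en-1-yl (formed and consumed in step 11) | CC1=CC2(OCCO2)CC(C)(C)C1(O)/C=C/C(C)=C/C=C/C(C)=C/C=C/C=C(C)/C=C/C=C(C)/C=C/C1=C(C)C[C@@H](O[Si](CC)(CC)CC)CC1(C)C | intermediate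
18 | (3'S,6E,6'E)-3,3-ethylenedioxy-3'-[(triethylsilyl)oxy]-4',5'-didehydro-4,5'-retro-β,β-carotene (formed and consumed in step 11) | CC1=CC2(OCCO2)CC(C)(C)\C1=C/C=C(C)/C=C/C=C(C)/C=C/C=C/C(C)=C/C=C/C(C)=C/C=C1/C(C)=C[C@@H](O[Si](CC)(CC)CC)CC1(C)C | intermediate
19 | (3'S,6E,6'E)-3'-[(triethylsilyl)oxy]-4',5'-didehydro-4,5'-retro-β,β-caroten-3-one | CC1=CC(=O)CC(C)(C)\C1=C/C=C(C)/C=C/C=C(C)/C=C/C=C/C(C)=C/C=C/C(C)=C/C=C1/C(C)=C[C@@H](O[Si](CC)(CC)CC)CC1(C)C | intermediate
20 | (3'S,6E,6'E)-3'-hydroxy-4',5'-didehydro-4,5'-retro-β,β-caroten-3-one (eschscholtzxanthone, CNP0279160.1) | CC1=CC(=O)CC(C)(C)\C1=C/C=C(C)/C=C/C=C(C)/C=C/C=C/C(C)=C/C=C/C(C)=C/C=C1/C(C)=C[C@@H](O)CC1(C)C | target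

**Step count and risks**

Total step count: 12. Longest linear sequence: 7 steps (steps 1, 2, 3, 4, 5, 11, 12; compounds 1, 2, 4, 5, 7, 9, 19, 20).

Steps most likely to fail:

Step 11. The acid stage may not funnel cleanly. The polyenyl cation may lose a proton unselectively and leave cross-conjugated isomers, the allylic C3' silyloxy carbon may ionise after the shift with loss of configuration, and the product may drift under acid towards its diketone tautomer. The fallback separates coupling and shift and replaces acid catalysis by activation under basic buffer. It sets out from 17, obtained by stopping step 11 after the Wittig stage (neutral aqueous work-up, chromatography on amine-deactivated silica). Treatment with MsCl and Et3N in CH2Cl2 at −20 °C should give the tertiary methanesulfonate of 17 F1, which ionises spontaneously; Et3N removes the C4' proton to give 18, this time isolated. Hydrolysis of the polyenyl ketal of 18 on wet silica gel or with dilute aqueous oxalic acid in THF returns to the route at 19.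

Step 12. Desilylation of the retro-polyenone may be accompanied by base-type isomerisation (deprotonation at C3' through the polyenone), by ionisation of the freed allylic alcohol, or by general degradation of the chromophore. The fallback removes the silyl group before the union, so that nothing is done after the key step. It sets out from 14: PPh3·HBr in MeOH at 20 °C should convert the dienylic alcohol to the phosphonium salt and methanolyse the silyl ether, giving the free-hydroxy phosphonium bromide F2. Wittig reaction of F2 with 9 (KOt-Bu, THF) followed by the brief catalytic p-TsOH stage of step 11 should pass through the C40 diol ketal F3 and the retro ketal with free C3' hydroxyl F4 and return directly at 20, the acid stage being quenched as soon as the long-wavelength chromophore is fully developed.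

Step 9. Oxidative addition and transmetalation at the tetrasubstituted, doubly flanked enol triflate may be slow, so that destannylation or homocoupling of 13 competes. The fallback builds the side chain linearly from 12 and returns at 14. A Heck reaction of 12 with but-3-en-2-one (Pd(OAc)2, PPh3, Et3N, DMF, 70 °C) should give the dienone (3E)-4-[(4R)-2,6,6-trimethyl-4-[(triethylsilyl)oxy]cyclohex-1-en-1-yl]but-3-en-2-one F5. Horner–Wadsworth–Emmons reaction with triethyl phosphonoacetate (NaH, THF) should give the ethyl pentadienoate F6, and i-Bu2AlH (CH2Cl2, −78 °C) reduces it to 14. The E/Z ratio at the new trisubstituted alkene is unimportant because that bond becomes a single bond in step 11.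

**Further compounds**

F1 | step 11 | tertiary methanesulfonate of 17 at the ring A carbinol carbon (not isolated) | CC1=CC2(OCCO2)CC(C)(C)C1(OS(C)(=O)=O)/C=C/C(C)=C/C=C/C(C)=C/C=C/C=C(C)/C=C/C=C(C)/C=C/C1=C(C)C[C@@H](O[Si](CC)(CC)CC)CC1(C)C
F2 | step 12 | [(2E,4E)-5-[(4R)-4-hydroxy-2,6,6-trimethylcyclohex-1-en-1-yl]-3-methylpenta-2,4-dien-1-yl]triphenylphosphonium bromide | CC1=C(/C=C/C(C)=C/C[P+](c2ccccc2)(c2ccccc2)c2ccccc2)C(C)(C)C[C@H](O)C1.[Br-]
F3 | step 12 | C40 diol ketal (17 without the silyl group; not isolated) | CC1=CC2(OCCO2)CC(C)(C)C1(O)/C=C/C(C)=C/C=C/C(C)=C/C=C/C=C(C)/C=C/C=C(C)/C=C/C1=C(C)C[C@@H](O)CC1(C)C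
F4 | step 12 | (3'S,6E,6'E)-3,3-ethylenedioxy-4',5'-didehydro-4,5'-retro-β,β-caroten-3'-ol (18 without the silyl group; not isolated) | CC1=CC2(OCCO2)CC(C)(C)\C1=C/C=C(C)/C=C/C=C(C)/C=C/C=C/C(C)=C/C=C/C(C)=C/C=C1/C(C)=C[C@@H](O)CC1(C)C
F5 | step 9 | (3E)-4-[(4R)-2,6,6-trimethyl-4-[(triethylsilyl)oxy]cyclohex-1-en-1-yl]but-3-en-2-one | CC(=O)/C=C/C1=C(C)C[C@@H](O[Si](CC)(CC)CC)CC1(C)C
F6 | step 9 | ethyl (2E,4E)-3-methyl-5-[(4R)-2,6,6-trimethyl-4-[(triethylsilyl)oxy]cyclohex-1-en-1-yl]penta-2,4-dienoate | CCOC(=O)/C=C(C)/C=C/C1=C(C)C[C@@H](O[Si](CC)(CC)CC)CC1(C)C
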